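## Retrosynthetic overview

1. Ring E is closed last by cyclodehydration of δ‑hydroxy ketone 28. The C6 quaternary centre comes from the C6 ketone 22 by one‑carbon homologation, formaldehyde aldol (C7) and Wittig chain extension (C4–C1).
2. Ring A comes from a double Mannich reaction (MeNH2, 2 CH2O) across C9/C23 of tricyclic ketone 20.
3. Rings B and C (key step) come from an intramolecular Buchner ring expansion of the anisole ring in diazo ester 14. The aryl OMe becomes the C6 carbonyl; the tert‑butyl ester that stabilises the carbene is later removed by decarboxylation.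
4. Diazo ester 14 comes from (R)‑indanylacetate 10 (Michael addition/diazo transfer, C17 by 1,2‑induction); 10 from asymmetric hydrogenation of indene 9 (C14); 9 from 7‑methoxy‑1‑indanone, made from phenol.
5. Ring order: D (indanone) → B + C (Buchner) → A (Mannich) → E (enol ether).

Assumption: locants C1–C27 count the atoms of the target SMILES from left to right (O8, O19, O20 and N25 included); ring A = piperidine, ring B = cycloheptene, ring C = ester‑bearing cyclopentane, ring D = cyclopentene, ring E = dihydropyran.

## Route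

Step 1
Reactants: 1 phenol; 2 3-chloropropanoyl chloride
Product: 5 7-hydroxy-2,3-dihydro-1H-inden-1-one, via phenyl 3-chloropropanoate 3 (not isolated), via 3-chloro-1-(2-hydroxyphenyl)propan-1-one 4 (not isolated)
Conditions: neat, 80 °C; then AlCl3 (4 equiv), 100 → 170 °C; ice/aq. HCl
Reagents that add atoms: none
Why: O‑acylation, then AlCl3‑mediated ortho‑Fries rearrangement (chelation control at high temperature) and intramolecular Friedel–Crafts alkylation by the β‑chloro ketone close ring D; no stereocentre is formed.

Step 2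
Reactants: 5 7-hydroxy-2,3-dihydro-1H-inden-1-one
Product: 6 7-methoxy-2,3-dihydro-1H-inden-1-one
Conditions: MeI, K2CO3, DMF, 50 °C
Reagents that add atoms: iodomethane, CI
Why: Williamson etherification of the phenol; the methyl ether later becomes the enol ether that masks the C6 ketone.

Step 3
Reactants: 6 7-methoxy-2,3-dihydro-1H-inden-1-one; 7 methyl 2-bromoacetate
Product: 9 methyl 2-(4-methoxy-1H-inden-3-yl)acetate, via hydroxy ester 8 (not isolated)
Conditions: Zn, THF, reflux; aq. NH4Cl; then TsOH·H2O (5 mol %), PhMe, 80 °C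
Reagents that add atoms: none
Why: Reformatsky addition to the aryl ketone, then acid‑catalysed E1 dehydration that equilibrates to the endocyclic (indene) alkene.

Step 4
Reactants: 9 methyl 2-(4-methoxy-1H-inden-3-yl)acetate
Product: 10 methyl 2-[(1R)-7-methoxy-2,3-dihydro-1H-inden-1-yl]acetate
Conditions: H2 (50 bar), [Ir(cod)(tBu-PHOX)][B(C6H3(CF3)2)4] (1 mol %, ligand antipode that gives the (R)-ester), CH2Cl2, rt
Reagents that add atoms: none
Why: Iridium P,N‑catalysed asymmetric hydrogenation of the trisubstituted styrenic alkene; the catalyst antipode sets C14 as (R), the only stereocentre installed by reagent control.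

Step 5
Reactants: 10 methyl 2-[(1R)-7-methoxy-2,3-dihydro-1H-inden-1-yl]acetate; 11 tert-butyl prop-2-enoate
Product: 14 5-tert-butyl 1-methyl (2R)-4-diazo-2-[(1R)-7-methoxy-2,3-dihydro-1H-inden-1-yl]pentanedioate, via lithium enolate 12 (not isolated), via trifluoroacetyl diester 13 (not isolated)
Conditions: LiN(iPr)2 (1.05 equiv), THF, −78 °C; 11; CF3CO2CH2CF3, −78 °C; aq. HCl; then MsN3, Et3N, H2O (1 equiv), MeCN, rt
Reagents that add atoms: methanesulfonyl azide, CS(=O)(=O)N=[N+]=[N-]
Why: Michael addition of the ester enolate to the acrylate, C‑trifluoroacetylation of the regiospecifically formed adduct enolate, then detrifluoroacetylative (Regitz/Danheiser‑type) diazo transfer; C17 is set by 1,2‑induction, the acrylate approaching the enolate (C14–H eclipsed, A(1,3) control) anti to the peri‑methoxyaryl face.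

Step 6
Reactants: 14 5-tert-butyl 1-methyl (2R)-4-diazo-2-[(1R)-7-methoxy-2,3-dihydro-1H-inden-1-yl]pentanedioate
Product: 16 tricyclic cycloheptatriene diester (rings B/C/D; C6–OMe; C6=C9 C10=C11 C12=C13; CO2tBu on C23 anti to H14; CO2Me on C17; H14/H17 cis), via norcaradiene 15 (not isolated)
Conditions: Rh2(O2CCPh3)4 (1 mol %), CH2Cl2, −78 °C → rt, slow addition of 14
Reagents that add atoms: none
Why: Proposed new method: the electrophilic rhodium carbenoid from the α‑alkyl‑α‑diazo ester should add through a five‑membered tether to the electron‑rich C13–C6(OMe) aryl bond on the peri side, and norcaradiene 15 should open by 6π disrotatory electrocyclisation to cycloheptatriene 16 (rings B and C, C12=C13 in place), with the bulky triphenylacetate ligands and low temperature suppressing 1,2‑hydride migration; the closest known chemistry is the intramolecular Buchner reaction of 1‑diazo‑4‑arylbutan‑2‑ones (azulenone synthesis) and Rh2(O2CCPh3)4‑catalysed cyclopropanation with α‑alkyl‑α‑diazo esters; the C23 configuration formed here is erased in step 8.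

Step 7
Reactants: 16 tricyclic cycloheptatriene diester
Product: 17 10,11-dihydro derivative of 16 (C6=C9 enol ether and C12=C13 retained)
Conditions: 2-nitrobenzenesulfonohydrazide, Et3N, CH2Cl2, rt
Reagents that add atoms: none
Why: Diimide reduction (concerted syn H2 transfer) takes the least substituted cis‑disubstituted C10=C11 bond and leaves the trisubstituted enol ether and the tetrasubstituted C12=C13 bond.

Step 8
Reactants: 17 10,11-dihydro derivative of 16
Product: 20 tricyclic keto ester (rings B/C/D; C6 ketone; C12=C13; CO2Me on C17; H14 H17 H23 all cis), via keto tert-butyl ester 18 (not isolated), via keto acid 19 (not isolated)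
Conditions: CF3CO2H, H2O (3 equiv), CH2Cl2, 0 °C → rt; evaporate; PhMe, 50 °C
Reagents that add atoms: water, O
Why: Acid hydrolysis of the enol ether unveils the C6 ketone, acidolysis of the tert‑butyl ester gives a β‑keto acid that decarboxylates on warming, and ketonisation from the less hindered face gives the β,γ‑unsaturated ketone (C23 is epimerisable and is reset in step 9).

Step 9
Reactants: 20 tricyclic keto ester
Product: 22 tetracyclic amino ketone (rings A–D; N-methyl; C6 ketone; C24 syn to H14; C9 C14 C17 C23 as in the target), via Mannich base 21 (not isolated)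
Conditions: MeNH2 (40 % aq., 1.1 equiv), CH2O (37 % aq., 2.2 equiv), AcOH, 60 °C; aq. NaHCO3
Reagents that add atoms: methylamine, CN; formaldehyde, C=O
Why: Double Mannich reaction (Robinson–Schöpf‑type annulation): aminomethylation at C9, then the tethered N‑methyl iminium is captured at C23 through the dienol on the face anti to the C17 ester (syn to H14), which fixes C23 and, through the bridge, C9.

Step 10
Reactants: 22 tetracyclic amino ketone
Product: 24 aldehyde (C6–H bearing CHO = C5; C6 epimers), via enol ether 23 (not isolated)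
Conditions: Ph3P(CH2OMe)Cl, KN(SiMe3)2 (0.95 equiv per salt), THF, 0 °C → rt; then 2 M HCl, THF, rt; aq. NaHCO3
Reagents that add atoms: (methoxymethyl)triphenylphosphonium chloride, COC[P+](c1ccccc1)(c1ccccc1)c1ccccc1.[Cl-]; water, O
Why: Wittig methoxymethylenation of the non‑enolisable bridging ketone (C9 is a bridgehead, C23 is quaternary) and enol ether hydrolysis give the one‑carbon homologated aldehyde; the C6 configuration is inconsequential because it is planarised in step 11.

Step 11
Reactants: 24 aldehyde
Product: 25 hydroxy aldehyde (C6 bears CHO = C5 syn to the N25 bridge and CH2OH = C7 syn to ring B)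
Conditions: CH2O (37 % aq., 5 equiv), K2CO3 (0.3 equiv), THF, 40 °C
Reagents that add atoms: formaldehyde, C=O
Why: Crossed aldol (Tollens‑type hydroxymethylation): formaldehyde should add to the exocyclic enolate from the cycloheptene face (one syn‑axial H and the flat C13) and not from the piperidine face (two syn‑axial H on C24/C27), so C7 ends syn to ring B and C5 syn to nitrogen, as in the target.

Step 12
Reactants: 25 hydroxy aldehyde; 26 1-(triphenyl-λ5-phosphanylidene)butan-2-one
Product: 27 (E)-enone (C6–CH=CH–C(O)Et with free C7–OH)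
Conditions: PhMe, 90 °C
Reagents that add atoms: none
Why: Wittig olefination with a stabilised ylide gives the (E)‑enone and adds C4, C3 and the ethyl group under neutral conditions that do not trigger retro‑aldol loss of formaldehyde.

Step 13
Reactants: 27 (E)-enone
Product: 29 target CNP0159589.3, via hydroxy ketone 28 (not isolated)
Conditions: H2 (1 atm), Pd/C (5 %), EtOAc, rt; filter; then (+)-camphor-10-sulfonic acid (1.2 equiv), 4 Å MS, PhMe, 60 °C; Et3N
Reagents that add atoms: none
Why: Hydrogenation of the electron‑poor disubstituted enone alkene (the tetrasubstituted C12=C13 bond is inert), then acid‑catalysed hemiketalisation and dehydration to the thermodynamically preferred endocyclic enol ether close ring E.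

## Compound list

1 | phenol | Oc1ccccc1 | starting material
2 | 3-chloropropanoyl chloride | ClCCC(Cl)=O | starting material
3 | phenyl 3-chloropropanoate | ClCCC(=O)Oc1ccccc1 | intermediate (not isolated)
4 | 3-chloro-1-(2-hydroxyphenyl)propan-1-one | ClCCC(=O)c1ccccc1O | intermediate (not isolated)
5 | 7-hydroxy-2,3-dihydro-1H-inden-1-one | O=C1CCc2cccc(O)c12 | intermediate
6 | 7-methoxy-2,3-dihydro-1H-inden-1-one | COc1cccc2CCC(=O)c12 | intermediate
7 | methyl 2-bromoacetate | COC(=O)CBr | starting material
8 | methyl 2-(1-hydroxy-7-methoxy-2,3-dihydro-1H-inden-1-yl)acetate (racemic) | COC(=O)CC1(O)CCc2cccc(OC)c12 | intermediate (not isolated)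
9 | methyl 2-(4-methoxy-1H-inden-3-yl)acetate | COC(=O)CC1=CCc2cccc(OC)c12 | intermediate
10 | methyl 2-[(1R)-7-methoxy-2,3-dihydro-1H-inden-1-yl]acetate | COc1cccc2c1[C@H](CC2)CC(=O)OC | intermediate
11 | tert-butyl prop-2-enoate | C=CC(=O)OC(C)(C)C | starting material
12 | lithium (4R)-1-tert-butoxy-5-methoxy-4-[(1R)-7-methoxy-2,3-dihydro-1H-inden-1-yl]-5-oxopent-1-en-1-olate | COc1cccc2c1[C@H](CC2)[C@H](C(=O)OC)CC=C([O-])OC(C)(C)C.[Li+] | intermediate (not isolated)
13 | 5-tert-butyl 1-methyl (2R)-2-[(1R)-7-methoxy-2,3-dihydro-1H-inden-1-yl]-4-(2,2,2-trifluoroacetyl)pentanedioate (C4 epimers) | COc1cccc2c1[C@H](CC2)[C@H](C(=O)OC)CC(C(=O)C(F)(F)F)C(=O)OC(C)(C)C | intermediate (not isolated)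
14 | 5-tert-butyl 1-methyl (2R)-4-diazo-2-[(1R)-7-methoxy-2,3-dihydro-1H-inden-1-yl]pentanedioate | COc1cccc2c1[C@H](CC2)[C@H](C(=O)OC)CC(=[N+]=[N-])C(=O)OC(C)(C)C | intermediate
15 | norcaradiene valence isomer of 16 (cyclopropane C6–C13–C23) | CO[C@]12C=CC=C3CC[C@@H]4[C@H](C(=O)OC)C[C@]1(C(=O)OC(C)(C)C)[C@]342 | intermediate (not isolated)
16 | tricyclic cycloheptatriene diester (rings B/C/D; C6–OMe; C6=C9, C10=C11, C12=C13; C23–CO2tBu anti to H14; C17–CO2Me; H14/H17 cis) | COC1=CC=CC2=C3[C@H](CC2)[C@H](C(=O)OC)C[C@]31C(=O)OC(C)(C)C | intermediate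
17 | 10,11-dihydro derivative of 16 | COC1=CCCC2=C3[C@H](CC2)[C@H](C(=O)OC)C[C@]31C(=O)OC(C)(C)C | intermediate
18 | C6 ketone with C23–CO2tBu (β-keto tert-butyl ester) | O=C1CCCC2=C3[C@H](CC2)[C@H](C(=O)OC)C[C@]31C(=O)OC(C)(C)C | intermediate (not isolated)
19 | C6 ketone with C23–CO2H (β-keto acid) | O=C1CCCC2=C3[C@H](CC2)[C@H](C(=O)OC)C[C@]31C(=O)O | intermediate (not isolated)
20 | tricyclic keto ester (rings B/C/D; C6 ketone; C12=C13; C17–CO2Me; H14, H17, H23 cis) | O=C1CCCC2=C3[C@H](CC2)[C@H](C(=O)OC)C[C@@H]31 | intermediate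
21 | C9-[(methylamino)methyl] derivative of 20 (Mannich base) | O=C1[C@@H](CNC)CCC2=C3[C@H](CC2)[C@H](C(=O)OC)C[C@@H]31 | intermediate (not isolated)
22 | tetracyclic amino ketone (rings A–D; N-methyl; C6 ketone; stereocentres C9, C14, C17, C23 as in the target) | O=C2[C@@H]1CCC3=C4[C@H](CC3)[C@H](C(=O)OC)C[C@@]42CN(C)C1 | intermediate
23 | C6 methoxymethylidene enol ether (E/Z mixture) | COC=C2[C@@H]1CCC3=C4[C@H](CC3)[C@H](C(=O)OC)C[C@@]42CN(C)C1 | intermediate (not isolated)
24 | C6 carbaldehyde (CHO carbon = C5; C6 epimers) | O=CC2[C@@H]1CCC3=C4[C@H](CC3)[C@H](C(=O)OC)C[C@@]42CN(C)C1 | intermediate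
25 | C6 formyl/hydroxymethyl compound (CHO = C5 syn to N bridge; CH2OH = C7 syn to ring B) | O=C[C@@]2(CO)[C@@H]1CCC3=C4[C@H](CC3)[C@H](C(=O)OC)C[C@@]42CN(C)C1 | intermediate
26 | 1-(triphenyl-λ5-phosphanylidene)butan-2-one | CCC(=O)C=P(c1ccccc1)(c1ccccc1)c1ccccc1 | starting material
27 | (E)-enone (C6–CH=CH–C(O)Et; C7–OH) | CCC(=O)/C=C/[C@@]2(CO)[C@@H]1CCC3=C4[C@H](CC3)[C@H](C(=O)OC)C[C@@]42CN(C)C1 | intermediate
28 | δ-hydroxy ketone (C6–CH2CH2C(O)Et; C7–OH) | CCC(=O)CC[C@@]2(CO)[C@@H]1CCC3=C4[C@H](CC3)[C@H](C(=O)OC)C[C@@]42CN(C)C1 | intermediate (not isolated)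
29 | CNP0159589.3 | CCC1=CC[C@@]2(CO1)[C@@H]1CCC3=C4[C@H](CC3)[C@H](C(=O)OC)C[C@@]42CN(C)C1 | target

## Step count and risks

Total step count: 13. Longest linear sequence: 13 (phenol to 29; all other inputs are commercial).

Steps most likely to fail:

Step 6 (Buchner ring expansion). The carbenoid has β‑hydrogens at C22, so 1,2‑hydride migration or C–H insertion may win over arene addition. The fallback sets out from 10 and comes back at 16, using a carbene without β‑hydrogens and removing the extra carbonyl afterwards. C‑acylation of the lithium enolate of 10 with tert‑butyl 3‑chloro‑3‑oxopropanoate gives 5-tert-butyl 1-methyl 2-[(1R)-7-methoxy-2,3-dihydro-1H-inden-1-yl]-3-oxopentanedioate F1. Diazo transfer (4‑acetamidobenzenesulfonyl azide, Et3N) gives the 4-diazo-3-oxo diester F2. Rh2(OAc)4 then effects the classical acceptor/acceptor Buchner reaction to the C22-keto cycloheptatriene diester F3. NaBH4 reduces the ring C ketone to the C22 alcohol F4, and dehydration towards the acidic C17–H (Burgess reagent) gives the C17=C22 enoate F5. Conjugate reduction with [(Ph3P)CuH]6, with protonation of the ester enolate anti to the C23 ester, returns to 16.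

Step 9 (double Mannich). The one‑pot annulation on a ketone with one tertiary, allylic α‑carbon may give oligomeric Mannich products. The fallback sets out from 20 and comes back at 22, forming the bonds one at a time. α‑Methylenation at the only CH2 α‑carbon (paraformaldehyde, N‑methylanilinium trifluoroacetate, THF, reflux) gives the C9-methylidene ketone F6. Aza‑Michael addition of MeNH2 gives Mannich base 21, isolated as its hydrochloride. CH2O in AcOH then closes ring A by intramolecular Mannich reaction at C23 to give 22.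

Step 11 (facial selectivity at C6). If formaldehyde enters from the piperidine face instead, the C6 epimer results. The fallback sets out from 24 and comes back at 28, reversing the order in which the two arms are attached so that the same facial preference gives the target configuration. Michael addition of 24 (pyrrolidine enamine or catalytic KOH) to pent‑1‑en‑3‑one gives the C6-formyl 3-oxopentyl keto aldehyde F7, with the aldehyde carbon now serving as C7. NaBH4 at −78 °C reduces only the aldehyde to give 28, which is cyclodehydrated as in step 13.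

Further compounds

F1 | step 6 | 5-tert-butyl 1-methyl 2-[(1R)-7-methoxy-2,3-dihydro-1H-inden-1-yl]-3-oxopentanedioate (C2 epimers) | COc1cccc2c1[C@H](CC2)C(C(=O)OC)C(=O)CC(=O)OC(C)(C)C
F2 | step 6 | 5-tert-butyl 1-methyl 4-diazo-2-[(1R)-7-methoxy-2,3-dihydro-1H-inden-1-yl]-3-oxopentanedioate | COc1cccc2c1[C@H](CC2)C(C(=O)OC)C(=O)C(=[N+]=[N-])C(=O)OC(C)(C)C
F3 | step 6 | C22-keto analogue of cycloheptatriene diester 16 | COC1=CC=CC2=C3[C@H](CC2)C(C(=O)OC)C(=O)[C@]31C(=O)OC(C)(C)C
F4 | step 6 | C22-hydroxy analogue of 16 (C22 epimers) | COC1=CC=CC2=C3[C@H](CC2)C(C(=O)OC)C(O)[C@]31C(=O)OC(C)(C)C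
F5 | step 6 | C17=C22 enoate analogue of 16 | COC1=CC=CC2=C3[C@H](CC2)C(C(=O)OC)=C[C@]31C(=O)OC(C)(C)C
F6 | step 9 | C9-methylidene derivative of ketone 20 | O=C1C(=C)CCC2=C3[C@H](CC2)[C@H](C(=O)OC)C[C@@H]31
F7 | step 11 | keto aldehyde (C6 bears CHO = C7 and CH2CH2C(O)Et) | CCC(=O)CC[C@@]2(C=O)[C@@H]1CCC3=C4[C@H](CC3)[C@H](C(=O)OC)C[C@@]42CN(C)C1
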